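**Retrosynthetic overview**

1. Last C–C bond: C8 of ring A to C1 of the diarylpropanol arm, made by Friedel–Crafts opening of a (2S,3S)-aryl oxirane at its benzylic carbon by C8 of a protected flavan. Inversion gives 1S; the oxirane carbon that keeps its oxygen becomes the 2S carbinol.
2. Ring C is disconnected at C2–C3. It is closed by an amine-catalysed 1,5-hydride shift/Mannich-type ring closure of an ortho-(arylmethoxy)cinnamaldehyde. C3 carries a temporary formyl group, which a Baeyer–Villiger oxidation turns into the 3-oxygen.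
3. Enabling feature: the C2–H bond is benzylic to ring B (para-oxygenated), alpha to O1, and 1,5 to C4 across O1–C8a–C4a of ring A. C4 is a CH2 in the target, so it can take the hydride and leave C2 (oxocarbenium) and C3 (enamine) to bond.
4. Arm: phloroglucinol (ring D) plus a cinnamyl alcohol (Friedel–Crafts), pivaloylation, Shi epoxidation.
5. Ring order: ring C is the only ring built (step 4). The oxirane is a temporary ring (made in step 10, opened in step 11). Ester cleavage and hydrogenolysis finish the route.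

Key step: step 4

Remark: the antipodes of the two chiral catalysts (steps 4 and 10) are assigned from the usual facial models of diarylprolinol silyl ethers and fructose-type dioxiranes; both antipodes of each are accessible, and the L-series ketone of step 10 is taken as purchasable.

**Route**

Step 1
Reactants: 1 2,4,6-trihydroxybenzaldehyde
Product: 2 4,6-bis(benzyloxy)-2-hydroxybenzaldehyde
Conditions: BnBr (2.05 equiv), K2CO3, DMF, 0 °C to rt
Reagents that add atoms: benzyl bromide, BrCc1ccccc1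
Why: Williamson etherification should stop at the 4,6-dibenzyl ether because the remaining 2-OH is locked in a hydrogen bond to the formyl group and is the least nucleophilic phenol.

Step 2
Reactants: 2 4,6-bis(benzyloxy)-2-hydroxybenzaldehyde; 3 3,4-bis(benzyloxy)benzyl chloride
Product: 4 2,4-bis(benzyloxy)-6-{[3,4-bis(benzyloxy)phenyl]methoxy}benzaldehyde
Conditions: K2CO3, DMF, 60 °C
Reagents that add atoms: none
Why: Williamson etherification of the last (chelated) phenol at higher temperature attaches ring B and the future C2 as an arylmethyl ether on the oxygen that becomes O1.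

Step 3
Reactants: 4 2,4-bis(benzyloxy)-6-{[3,4-bis(benzyloxy)phenyl]methoxy}benzaldehyde; 5 (triphenylphosphoranylidene)acetaldehyde
Product: 6 (E)-3-(2,4-bis(benzyloxy)-6-{[3,4-bis(benzyloxy)phenyl]methoxy}phenyl)prop-2-enal
Conditions: toluene, 90 °C
Reagents that add atoms: none
Why: Wittig olefination with the stabilised formyl ylide should give the (E)-cinnamaldehyde and brings in C3 together with the temporary formyl carbon.

Step 4
Reactants: 6 (E)-3-(2,4-bis(benzyloxy)-6-{[3,4-bis(benzyloxy)phenyl]methoxy}phenyl)prop-2-enal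
Product: 9 (2S,3S)-5,7-bis(benzyloxy)-2-[3,4-bis(benzyloxy)phenyl]chromane-3-carbaldehyde, via iminium ion 7 (not isolated), via oxocarbenium enamine 8 (not isolated)
Conditions: (R)-2-{bis[3,5-bis(trifluoromethyl)phenyl](trimethylsilyloxy)methyl}pyrrolidine (20 mol%), CF3CO2H (20 mol%), ClCH2CH2Cl, 40 °C
Reagents that add atoms: none
Why: Proposed new method: the amine and 6 form the iminium ion 7, whose beta-carbon (C4) takes a hydride from the C2–H bond through a six-membered 1,5-transfer across O1–C8a–C4a, and the aryl-oxocarbenium ion and enamine held together in 8 then collapse by Mannich-type attack of C3 on C2 before hydrolysis frees the catalyst. The closest known reaction types are the amine-catalysed asymmetric 1,5-hydride shift/ring closure of ortho-(dialkylamino)cinnamaldehydes to tetrahydroquinoline-3-carbaldehydes and the Lewis-acid-catalysed hydride shift/cyclisation of ortho-vinylaryl alkyl or benzyl ethers bearing acceptor alkenes to 2-substituted chromans; an aryl benzyl ether as hydride donor under iminium/enamine control has not been shown. Ring C closes in a 6-(enolexo)-endo-trig mode on the oxocarbenium carbon. C3 is set by the catalyst, whose diaryl(silyloxy)methyl group shields one face of the E-enamine so that the (R)-amine should lead to 3S, and C2 is set relative to C3 by a chair-like transition state with ring B pseudo-equatorial (trans), a preference reinforced because C3 can still epimerise through the enamine to the diequatorial aldehyde. The step needs the hydride to come from O1–CH2–ring B and not from the 5-O-benzyl group that also flanks the acceptor; the para-benzyloxy group of ring B, which stabilises the developing oxocarbenium ion, secures this, while the ortho,ortho'-disubstitution twists ring A out of conjugation and holds the C2–H bond over C4.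

Step 5
Reactants: 9 (2S,3S)-5,7-bis(benzyloxy)-2-[3,4-bis(benzyloxy)phenyl]chromane-3-carbaldehyde
Product: 10 (2R,3S)-5,7-bis(benzyloxy)-2-[3,4-bis(benzyloxy)phenyl]chroman-3-yl formate
Conditions: mCPBA, CH2Cl2, 0 °C
Reagents that add atoms: 3-chloroperoxybenzoic acid, OOC(=O)c1cccc(Cl)c1
Why: Baeyer–Villiger oxidation of the alpha-branched aldehyde lets the secondary carbon C3 migrate from carbon to oxygen with retention, so the trans aldehyde should give the (2R,3S) formate (the change of the C2 descriptor is a priority change only).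

Step 6
Reactants: 11 3,4-bis(benzyloxy)benzaldehyde; 5 (triphenylphosphoranylidene)acetaldehyde
Product: 12 (E)-3-[3,4-bis(benzyloxy)phenyl]prop-2-enal
Conditions: toluene, 80 °C
Reagents that add atoms: none
Why: Wittig olefination with the stabilised ylide should give the (E)-enal.

Step 7
Reactants: 12 (E)-3-[3,4-bis(benzyloxy)phenyl]prop-2-enal
Product: 13 (E)-3-[3,4-bis(benzyloxy)phenyl]prop-2-en-1-ol
Conditions: NaBH4, CeCl3·7H2O, MeOH, 0 °C
Reagents that add atoms: none
Why: Luche reduction delivers hydride 1,2 to the enal and leaves the (E)-alkene untouched.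

Step 8
Reactants: 13 (E)-3-[3,4-bis(benzyloxy)phenyl]prop-2-en-1-ol; 14 phloroglucinol (benzene-1,3,5-triol)
Product: 15 2-[(2E)-3-[3,4-bis(benzyloxy)phenyl]prop-2-en-1-yl]benzene-1,3,5-triol
Conditions: 14 (4 equiv), p-TsOH·H2O (10 mol%), 1,4-dioxane, rt
Reagents that add atoms: none
Why: In this acid-catalysed Friedel–Crafts alkylation the cinnamyl cation is attacked at its terminal carbon by the threefold-symmetric triol (no regiochemical choice on ring D), and the excess of 14 suppresses double alkylation.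

Step 9
Reactants: 15 2-[(2E)-3-[3,4-bis(benzyloxy)phenyl]prop-2-en-1-yl]benzene-1,3,5-triol
Product: 16 2-[(2E)-3-[3,4-bis(benzyloxy)phenyl]prop-2-en-1-yl]benzene-1,3,5-triyl tris(2,2-dimethylpropanoate)
Conditions: PivCl, pyridine, DMAP (cat.), CH2Cl2, 0 °C to rt
Reagents that add atoms: pivaloyl chloride, CC(C)(C)C(Cl)=O
Why: Acylation of the three phenols gives pivalates that make ring D electron-poor (no self-alkylation or ortho-oxygen participation in step 11) and are hindered enough to survive the pH 10.5 medium of step 10.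

Step 10
Reactants: 16 2-[(2E)-3-[3,4-bis(benzyloxy)phenyl]prop-2-en-1-yl]benzene-1,3,5-triyl tris(2,2-dimethylpropanoate)
Product: 17 2-{[(2S,3S)-3-[3,4-bis(benzyloxy)phenyl]oxiran-2-yl]methyl}benzene-1,3,5-triyl tris(2,2-dimethylpropanoate)
Conditions: 1,2:4,5-di-O-isopropylidene-beta-L-erythro-2,3-hexodiulo-2,6-pyranose (30 mol%), Oxone (2KHSO5·KHSO4·K2SO4), K2CO3, Bu4NHSO4, MeCN–CH2(OMe)2–aqueous Na2B4O7 buffer (pH 10.5), 0 °C; product used crude
Reagents that add atoms: potassium peroxymonosulfate (active part of Oxone), [K+].[O-]S(=O)(=O)OO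
Why: In this Shi epoxidation the chiral dioxirane transfers oxygen to the electron-rich trans-alkene through a spiro transition state, and the L-series ketone should give the (2S,3S)-oxirane, the mirror image of the (R,R)-oxiranes that the D-fructose-derived ketone gives with trans-beta-alkylstyrenes.

Step 11
Reactants: 10 (2R,3S)-5,7-bis(benzyloxy)-2-[3,4-bis(benzyloxy)phenyl]chroman-3-yl formate; 17 2-{[(2S,3S)-3-[3,4-bis(benzyloxy)phenyl]oxiran-2-yl]methyl}benzene-1,3,5-triyl tris(2,2-dimethylpropanoate)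
Product: 18 (2R,3S)-5,7-bis(benzyloxy)-2-[3,4-bis(benzyloxy)phenyl]-8-{(1S,2S)-1-[3,4-bis(benzyloxy)phenyl]-2-hydroxy-3-[2,4,6-tris(pivaloyloxy)phenyl]propyl}chroman-3-yl formate
Conditions: 10 (1.5 equiv), BF3·OEt2 (20 mol%), 4 Å molecular sieves, CH2Cl2, −78 to −40 °C
Reagents that add atoms: none
Why: In this Lewis-acid-promoted Friedel–Crafts alkylation of an arene by an aryl oxirane, BF3 opens the oxirane at the para-benzyloxy-stabilised benzylic carbon and C8 of 10 (the ring A position at which 5,7-di-O-benzyl flavans are alkylated by benzylic cations) enters anti to the departing oxygen, so inversion sets 1S while the carbinol carbon keeps the 2S configuration of the oxirane.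

Step 12
Reactants: 18 (2R,3S)-5,7-bis(benzyloxy)-2-[3,4-bis(benzyloxy)phenyl]-8-{(1S,2S)-1-[3,4-bis(benzyloxy)phenyl]-2-hydroxy-3-[2,4,6-tris(pivaloyloxy)phenyl]propyl}chroman-3-yl formate
Product: 19 (2R,3S)-5,7-bis(benzyloxy)-2-[3,4-bis(benzyloxy)phenyl]-8-{(1S,2S)-1-[3,4-bis(benzyloxy)phenyl]-2-hydroxy-3-(2,4,6-trihydroxyphenyl)propyl}chroman-3-ol
Conditions: NaOMe (6 equiv), MeOH–THF, 0 °C to rt, argon; then AcOH
Reagents that add atoms: none
Why: Base-mediated transesterification (Zemplén type) removes the formate and the three aryl pivalates while both catechol rings are still benzylated, so no base-labile free 4'-hydroxyflavan is exposed.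

Step 13
Reactants: 19 (2R,3S)-5,7-bis(benzyloxy)-2-[3,4-bis(benzyloxy)phenyl]-8-{(1S,2S)-1-[3,4-bis(benzyloxy)phenyl]-2-hydroxy-3-(2,4,6-trihydroxyphenyl)propyl}chroman-3-ol
Product: 20 (2R,3S)-2-(3,4-dihydroxyphenyl)-8-[(1S,2S)-1-(3,4-dihydroxyphenyl)-2-hydroxy-3-(2,4,6-trihydroxyphenyl)propyl]chromane-3,5,7-triol
Conditions: H2 (1 atm), Pd(OH)2/C, THF–MeOH, rt
Reagents that add atoms: none
Why: Hydrogenolysis of the six benzyl ethers under neutral conditions should free the phenols without touching the stereocentres or the C2–O1 bond, as is usual for benzylated flavan-3-ols.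

**Compound list**

1 | 2,4,6-trihydroxybenzaldehyde | O=Cc1c(O)cc(O)cc1O | starting material
2 | 4,6-bis(benzyloxy)-2-hydroxybenzaldehyde | O=Cc1c(O)cc(OCc2ccccc2)cc1OCc1ccccc1 | intermediate
3 | 3,4-bis(benzyloxy)benzyl chloride | ClCc1ccc(OCc2ccccc2)c(OCc2ccccc2)c1 | starting material
4 | 2,4-bis(benzyloxy)-6-{[3,4-bis(benzyloxy)phenyl]methoxy}benzaldehyde | O=Cc1c(OCc2ccccc2)cc(OCc2ccccc2)cc1OCc1ccc(OCc2ccccc2)c(OCc2ccccc2)c1 | intermediate
5 | (triphenylphosphoranylidene)acetaldehyde | O=CC=P(c1ccccc1)(c1ccccc1)c1ccccc1 | starting material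
6 | (E)-3-(2,4-bis(benzyloxy)-6-{[3,4-bis(benzyloxy)phenyl]methoxy}phenyl)prop-2-enal | O=C/C=C/c1c(OCc2ccccc2)cc(OCc2ccccc2)cc1OCc1ccc(OCc2ccccc2)c(OCc2ccccc2)c1 | intermediate
7 | iminium ion of 6 with the (R)-pyrrolidine catalyst (E,E; cation of the trifluoroacetate salt; not isolated) | C[Si](C)(C)OC(c1cc(C(F)(F)F)cc(C(F)(F)F)c1)(c1cc(C(F)(F)F)cc(C(F)(F)F)c1)[C@H]1CCC\[N+]1=C/C=C/c1c(OCc2ccccc2)cc(OCc2ccccc2)cc1OCc1ccc(OCc2ccccc2)c(OCc2ccccc2)c1 | intermediate
8 | oxocarbenium enamine formed from 7 by the 1,5-hydride shift (cation; not isolated) | C[Si](C)(C)OC(c1cc(C(F)(F)F)cc(C(F)(F)F)c1)(c1cc(C(F)(F)F)cc(C(F)(F)F)c1)[C@H]1CCCN1/C=C/Cc1c(OCc2ccccc2)cc(OCc2ccccc2)cc1/[O+]=C/c1ccc(OCc2ccccc2)c(OCc2ccccc2)c1 | intermediate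
9 | (2S,3S)-5,7-bis(benzyloxy)-2-[3,4-bis(benzyloxy)phenyl]chromane-3-carbaldehyde (2,3-trans) | c1c(OCc2ccccc2)cc(OCc2ccccc2)c2c1O[C@H](c1ccc(OCc3ccccc3)c(OCc3ccccc3)c1)[C@@H](C=O)C2 | intermediate
10 | (2R,3S)-5,7-bis(benzyloxy)-2-[3,4-bis(benzyloxy)phenyl]chroman-3-yl formate | c1c(OCc2ccccc2)cc(OCc2ccccc2)c2c1O[C@H](c1ccc(OCc3ccccc3)c(OCc3ccccc3)c1)[C@@H](OC=O)C2 | intermediate
11 | 3,4-bis(benzyloxy)benzaldehyde | O=Cc1ccc(OCc2ccccc2)c(OCc2ccccc2)c1 | starting material
12 | (E)-3-[3,4-bis(benzyloxy)phenyl]prop-2-enal | O=C/C=C/c1ccc(OCc2ccccc2)c(OCc2ccccc2)c1 | intermediate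
13 | (E)-3-[3,4-bis(benzyloxy)phenyl]prop-2-en-1-ol | OC/C=C/c1ccc(OCc2ccccc2)c(OCc2ccccc2)c1 | intermediate
14 | phloroglucinol (benzene-1,3,5-triol) | Oc1cc(O)cc(O)c1 | starting material
15 | 2-[(2E)-3-[3,4-bis(benzyloxy)phenyl]prop-2-en-1-yl]benzene-1,3,5-triol | Oc1cc(O)c(C/C=C/c2ccc(OCc3ccccc3)c(OCc3ccccc3)c2)c(O)c1 | intermediate
16 | 2-[(2E)-3-[3,4-bis(benzyloxy)phenyl]prop-2-en-1-yl]benzene-1,3,5-triyl tris(2,2-dimethylpropanoate) | CC(C)(C)C(=O)Oc1cc(OC(=O)C(C)(C)C)c(C/C=C/c2ccc(OCc3ccccc3)c(OCc3ccccc3)c2)c(OC(=O)C(C)(C)C)c1 | intermediate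
17 | 2-{[(2S,3S)-3-[3,4-bis(benzyloxy)phenyl]oxiran-2-yl]methyl}benzene-1,3,5-triyl tris(2,2-dimethylpropanoate) (trans-oxirane) | CC(C)(C)C(=O)Oc1cc(OC(=O)C(C)(C)C)c(C[C@@H]2O[C@H]2c2ccc(OCc3ccccc3)c(OCc3ccccc3)c2)c(OC(=O)C(C)(C)C)c1 | intermediate
18 | (2R,3S)-5,7-bis(benzyloxy)-2-[3,4-bis(benzyloxy)phenyl]-8-{(1S,2S)-1-[3,4-bis(benzyloxy)phenyl]-2-hydroxy-3-[2,4,6-tris(pivaloyloxy)phenyl]propyl}chroman-3-yl formate | CC(C)(C)C(=O)Oc1cc(OC(=O)C(C)(C)C)c(C[C@H](O)[C@@H](c2ccc(OCc3ccccc3)c(OCc3ccccc3)c2)c2c(OCc3ccccc3)cc(OCc3ccccc3)c3c2O[C@H](c2ccc(OCc4ccccc4)c(OCc4ccccc4)c2)[C@@H](OC=O)C3)c(OC(=O)C(C)(C)C)c1 | intermediate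
19 | (2R,3S)-5,7-bis(benzyloxy)-2-[3,4-bis(benzyloxy)phenyl]-8-{(1S,2S)-1-[3,4-bis(benzyloxy)phenyl]-2-hydroxy-3-(2,4,6-trihydroxyphenyl)propyl}chroman-3-ol | Oc1cc(O)c(C[C@H](O)[C@@H](c2ccc(OCc3ccccc3)c(OCc3ccccc3)c2)c2c(OCc3ccccc3)cc(OCc3ccccc3)c3c2O[C@H](c2ccc(OCc4ccccc4)c(OCc4ccccc4)c2)[C@@H](O)C3)c(O)c1 | intermediate
20 | (2R,3S)-2-(3,4-dihydroxyphenyl)-8-[(1S,2S)-1-(3,4-dihydroxyphenyl)-2-hydroxy-3-(2,4,6-trihydroxyphenyl)propyl]chromane-3,5,7-triol (CNP0175733.2) | Oc1cc(O)c(C[C@H](O)[C@@H](c2ccc(O)c(O)c2)c2c(O)cc(O)c3c2O[C@H](c2ccc(O)c(O)c2)[C@@H](O)C3)c(O)c1 | target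

**Step count and risks**

Total step count: 13 steps. Longest linear sequence: 8 steps (steps 1–5, then 11–13; the arm, steps 6–10 then 11–13, is equally long).

Steps most likely to fail:

Step 4 (Proposed new method). The hydride transfer may be too slow on the electron-rich iminium ion. Water may intercept the oxocarbenium ion before the C–C bond forms (loss of the ring B arylmethyl group). Facial control by the amine may be poor. The fallback uses known chemistry and still closes ring C through the C2–C3 bond, now as C2=C3. It sets out from 11 and comes back at 10. 11 is oxidised (NaClO2, NaH2PO4, 2-methylbut-2-ene, t-BuOH–H2O) to 3,4-bis(benzyloxy)benzoic acid F1. Commercial 3,5-bis(benzyloxy)phenol is O-allylated (allyl bromide, K2CO3, acetone) to 1-(allyloxy)-3,5-bis(benzyloxy)benzene F2, which rearranges (aromatic Claisen, N,N-diethylaniline, 190 °C; both ortho positions are equivalent) to 2-allyl-3,5-bis(benzyloxy)phenol F3. Esterification of F3 with F1 (EDC·HCl, DMAP, CH2Cl2) gives 2-allyl-3,5-bis(benzyloxy)phenyl 3,4-bis(benzyloxy)benzoate F4. Olefinic-ester cyclisation with the Takai–Utimoto titanium ethylidene reagent (TiCl4, Zn, PbCl2, TMEDA, CH3CHBr2, THF) closes C2=C3 to 5,7-bis(benzyloxy)-2-[3,4-bis(benzyloxy)phenyl]-4H-chromene F5. Asymmetric hydroboration–oxidation with monoisopinocampheylborane (IpcBH2, THF, −25 °C; then NaBO3), the antipode of the borane being chosen for this sense, adds H to C2 and OH to C3 on one face (trans) and should give (2R,3S)-5,7-bis(benzyloxy)-2-[3,4-bis(benzyloxy)phenyl]chroman-3-ol F6. Formylation (HCO2H, Ac2O, pyridine) returns 10.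

Step 11. Meinwald rearrangement of the electron-rich oxirane to the benzyl ketone may outrun the bimolecular arylation, and a long-lived benzylic cation may leak facial selectivity. The fallback replaces direct oxirane opening by a benzylic acetate coupling under neighbouring-group control. It sets out from 17 and comes back at 19. Acetolysis of 17 (AcOH, NaOAc, rt) opens the oxirane at the benzylic carbon with inversion to (1R,2S)-1-[3,4-bis(benzyloxy)phenyl]-2-hydroxy-3-[2,4,6-tris(pivaloyloxy)phenyl]propyl acetate F7. Acetylation (Ac2O, pyridine) gives (1R,2S)-1-[3,4-bis(benzyloxy)phenyl]-3-[2,4,6-tris(pivaloyloxy)phenyl]propane-1,2-diyl diacetate F8. With TMSOTf (CH2Cl2, −40 °C) and 10, the benzylic acetate should ionise with participation of the neighbouring acetate to the trans-1,3-dioxolan-2-ylium ion, which C8 opens anti. This should give the 2-O-acetate of 18, (2R,3S)-8-{(1S,2S)-2-acetoxy-1-[3,4-bis(benzyloxy)phenyl]-3-[2,4,6-tris(pivaloyloxy)phenyl]propyl}-5,7-bis(benzyloxy)-2-[3,4-bis(benzyloxy)phenyl]chroman-3-yl formate F9. The conditions of step 12 then remove the acetate as well and give 19.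

Step 5. In the peracid adduct the formyl hydrogen may migrate in place of C3 (giving the carboxylic acid), or the peracid may attack the electron-rich ring A. The fallback goes through the methyl ketone, where secondary-alkyl migration is reliable. It sets out from 9 and comes back at 19. MeMgBr (THF, −78 °C) gives 1-[(2S,3R)-5,7-bis(benzyloxy)-2-[3,4-bis(benzyloxy)phenyl]chroman-3-yl]ethan-1-ol F10 (carbinol epimers; same spatial arrangement at C2 and C3 as in 9). Dess–Martin periodinane gives 1-[(2S,3S)-5,7-bis(benzyloxy)-2-[3,4-bis(benzyloxy)phenyl]chroman-3-yl]ethan-1-one F11. Baeyer–Villiger oxidation (mCPBA, Na2HPO4, CH2Cl2), in which C3 migrates in preference to methyl with retention, gives (2R,3S)-5,7-bis(benzyloxy)-2-[3,4-bis(benzyloxy)phenyl]chroman-3-yl acetate F12. F12 takes the place of 10 in step 11 and should give (2R,3S)-5,7-bis(benzyloxy)-2-[3,4-bis(benzyloxy)phenyl]-8-{(1S,2S)-1-[3,4-bis(benzyloxy)phenyl]-2-hydroxy-3-[2,4,6-tris(pivaloyloxy)phenyl]propyl}chroman-3-yl acetate F13. The conditions of step 12 bring the route back at 19.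

Further compounds
F1 | step 4 | 3,4-bis(benzyloxy)benzoic acid | OC(=O)c1ccc(OCc2ccccc2)c(OCc2ccccc2)c1
F2 | step 4 | 1-(allyloxy)-3,5-bis(benzyloxy)benzene | C=CCOc1cc(OCc2ccccc2)cc(OCc2ccccc2)c1
F3 | step 4 | 2-allyl-3,5-bis(benzyloxy)phenol | C=CCc1c(O)cc(OCc2ccccc2)cc1OCc1ccccc1
F4 | step 4 | 2-allyl-3,5-bis(benzyloxy)phenyl 3,4-bis(benzyloxy)benzoate | C=CCc1c(OC(=O)c2ccc(OCc3ccccc3)c(OCc3ccccc3)c2)cc(OCc2ccccc2)cc1OCc1ccccc1
F5 | step 4 | 5,7-bis(benzyloxy)-2-[3,4-bis(benzyloxy)phenyl]-4H-chromene | C1C=C(c2ccc(OCc3ccccc3)c(OCc3ccccc3)c2)Oc2cc(OCc3ccccc3)cc(OCc3ccccc3)c21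
F6 | step 4 | (2R,3S)-5,7-bis(benzyloxy)-2-[3,4-bis(benzyloxy)phenyl]chroman-3-ol | c1c(OCc2ccccc2)cc(OCc2ccccc2)c2c1O[C@H](c1ccc(OCc3ccccc3)c(OCc3ccccc3)c1)[C@@H](O)C2
F7 | step 11 | (1R,2S)-1-[3,4-bis(benzyloxy)phenyl]-2-hydroxy-3-[2,4,6-tris(pivaloyloxy)phenyl]propyl acetate | CC(C)(C)C(=O)Oc1cc(OC(=O)C(C)(C)C)c(C[C@H](O)[C@H](OC(C)=O)c2ccc(OCc3ccccc3)c(OCc3ccccc3)c2)c(OC(=O)C(C)(C)C)c1
F8 | step 11 | (1R,2S)-1-[3,4-bis(benzyloxy)phenyl]-3-[2,4,6-tris(pivaloyloxy)phenyl]propane-1,2-diyl diacetate | CC(C)(C)C(=O)Oc1cc(OC(=O)C(C)(C)C)c(C[C@H](OC(C)=O)[C@H](OC(C)=O)c2ccc(OCc3ccccc3)c(OCc3ccccc3)c2)c(OC(=O)C(C)(C)C)c1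
F9 | step 11 | (2R,3S)-8-{(1S,2S)-2-acetoxy-1-[3,4-bis(benzyloxy)phenyl]-3-[2,4,6-tris(pivaloyloxy)phenyl]propyl}-5,7-bis(benzyloxy)-2-[3,4-bis(benzyloxy)phenyl]chroman-3-yl formate | CC(C)(C)C(=O)Oc1cc(OC(=O)C(C)(C)C)c(C[C@H](OC(C)=O)[C@@H](c2ccc(OCc3ccccc3)c(OCc3ccccc3)c2)c2c(OCc3ccccc3)cc(OCc3ccccc3)c3c2O[C@H](c2ccc(OCc4ccccc4)c(OCc4ccccc4)c2)[C@@H](OC=O)C3)c(OC(=O)C(C)(C)C)c1
F10 | step 5 | 1-[(2S,3R)-5,7-bis(benzyloxy)-2-[3,4-bis(benzyloxy)phenyl]chroman-3-yl]ethan-1-ol (carbinol epimers) | c1c(OCc2ccccc2)cc(OCc2ccccc2)c2c1O[C@H](c1ccc(OCc3ccccc3)c(OCc3ccccc3)c1)[C@@H](C(C)O)C2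
F11 | step 5 | 1-[(2S,3S)-5,7-bis(benzyloxy)-2-[3,4-bis(benzyloxy)phenyl]chroman-3-yl]ethan-1-one | c1c(OCc2ccccc2)cc(OCc2ccccc2)c2c1O[C@H](c1ccc(OCc3ccccc3)c(OCc3ccccc3)c1)[C@@H](C(C)=O)C2
F12 | step 5 | (2R,3S)-5,7-bis(benzyloxy)-2-[3,4-bis(benzyloxy)phenyl]chroman-3-yl acetate | c1c(OCc2ccccc2)cc(OCc2ccccc2)c2c1O[C@H](c1ccc(OCc3ccccc3)c(OCc3ccccc3)c1)[C@@H](OC(C)=O)C2
F13 | step 5 | (2R,3S)-5,7-bis(benzyloxy)-2-[3,4-bis(benzyloxy)phenyl]-8-{(1S,2S)-1-[3,4-bis(benzyloxy)phenyl]-2-hydroxy-3-[2,4,6-tris(pivaloyloxy)phenyl]propyl}chroman-3-yl acetate | CC(C)(C)C(=O)Oc1cc(OC(=O)C(C)(C)C)c(C[C@H](O)[C@@H](c2ccc(OCc3ccccc3)c(OCc3ccccc3)c2)c2c(OCc3ccccc3)cc(OCc3ccccc3)c3c2O[C@H](c2ccc(OCc4ccccc4)c(OCc4ccccc4)c2)[C@@H](OC(C)=O)C3)c(OC(=O)C(C)(C)C)c1
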